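# Proposed synthesis of CNP0346147.1 (30)

Atom labels used throughout: ring B of the chroman-2,4-dione is O1–C2–C3–C4–C4a–C8a, fused to benzene ring A. Farnesyl means (2E,6E)-3,7,11-trimethyldodeca-2,6,10-trien-1-yl (C1'–C12'). The seventeen-carbon chain on C3 is C1''–C17''.

## The problem

Compound 30 is a chroman-2,4-dione whose C3 is a quaternary stereocentre between the two ring carbonyls; C3 carries farnesyl and a chain with a C3'' ketone, a C4''–C7'' diyne, an (S)-carbinol at C8'' and a Z C9''=C10'' alkene. The two stereocentres, C3 (S) and C8'' (S), are separated by an ethylene unit and a linear ynone–diyne rod, so neither can direct the other and each has to be set by reagent control in its own fragment. C3 is the hard one: both alkyl groups begin with CH2, so an open-chain enolate or a prochiral malonate offers a catalyst two arms that differ only beyond the second carbon. The functional groups tolerate little: ring B is an aryl ester of a β-keto acid without α-hydrogen and is opened by alkoxides, amines and hard organometallics, the diynone is a strong Michael acceptor, the C8'' carbinol is both allylic and propargylic, the farnesyl triene cyclises in strong acid, and the Z alkene must not isomerise. The C3''–C4'' bond and the ynone therefore have to be made late under neutral conditions, with the C8'' hydroxyl masked to the end. The enabling feature is that C1'', C2'' and C3'' can be closed with C3, C2 and one oxygen into a six-membered enol lactone (a 3,4-dihydro-2H-pyran-2-one) that stores C3'' at the aldehyde level as an enol ester. In that ring C1'' lies inside and farnesyl outside, so the C2–C3 enolate has a single geometry. The lactone is also an activated enol ester that a phenol ortho to the future C4 ketone can later take over, which converts the auxiliary ring into ring B and the side-chain aldehyde without touching C3.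

## Retrosynthesis

**30 back to 28.** The last two operations change functional groups only. The C8'' O–Si bond of 29 is cut in the final step, and the C3'' ketone of 29 is traced to the carbinol of 28. The ynone is held back because it is the most electrophilic group of the target and because a C3'' carbinol is what a carbonyl addition delivers. The forward steps must oxidise C3'' while C8'' is masked and must remove silicon with acidic fluoride, since basic fluoride would attack the diynone and ring B.

**28 to 17 and 27.** The C3''–C4'' bond is cut. This places C3 in aldehyde 17 and C8'' in iododiyne 27, so each stereocentre is made in its own fragment. The neighbouring cut at C5''–C6'' would need two alkyne fragments and an amine-containing coupling medium. A cut at C2''–C3'' would need an acyl anion equivalent. The forward reaction must add an alkynyl nucleophile to an aldehyde in the presence of the ketone and aryl lactone of ring B, which calls for an organochromium reagent and excludes lithium or magnesium acetylides.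

**17 to 15.** The O1–C2 bond of ring B is cut and C2 is rejoined to the C3'' oxygen, which gives the enol lactone 15 (through phenol 16). Ring B becomes a simple aroyl substituent and the aldehyde chain is folded into the auxiliary ring. The forward reaction must unmask the phenol without external nucleophiles and then transfer the acyl group downhill, from enol ester to aryl ester, with tautomerisation of the released enol to the aldehyde.

**15 to 9 and 14.** The C3–C4 bond is cut, which is the key disconnection. Cutting C3–C1' or C3–C1'' instead would put the stereo-determining step on an alkylation, where the two CH2 arms are hard to tell apart or the electrophile has regiochemical freedom. The C3–C4 cut lets the enol-lactone ring of ketene acetal 9 fix the enolate geometry. Anhydride 14 supplies the aroyl group and the carboxylate that activates silicon. The forward reaction must be an enantioface-selective C-aroylation under a chiral isothiourea.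

**9 to 1 and 2.** Ketene acetal 9 comes from enol lactone 7 by O-silylation of enolate 8. Lactone 7 comes from aldehyde acid 6 by cyclodehydration. Acid 6 comes from ester 4 by saponification (carboxylate 5) and acetal hydrolysis. Ester 4 comes from ester 1 by cutting the C3–C1' bond to farnesyl bromide 2 (enolate 3). Farnesyl enters by an SN2 alkylation in which alkene geometry and regiochemistry are not at stake. The α-centre of 4, 6 and 7 is racemic and becomes sp2 in 9.

**14 to 10.** The central C(O)–O bond of anhydride 14 is cut to acid 12 and acid chloride 13, and 13 is itself made from 12. The two O–Si bonds of bis-silyl ester 11, the precursor of 12, lead back to salicylic acid 10. A symmetrical anhydride is preferred to a mixed one because it offers the catalyst only one kind of acyl group. The forward steps need a silyl ether that survives neutral chloride activation and carboxylate and is removed by fluoride.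

**27 to 21 and 18.** The C–I bond of 27 is traced to the C–Si bond of 26, and the O–Si bond of 26 to carbinol 25. Cutting the C7''–C8'' bond of 25 gives Z-enal 23 and silyl-diyne 20 (through zinc alkynylide 24). This is the shortest way to the carbinol and puts the stereocentre under catalyst control. Enal 23 comes from alcohol 22 and alkyne 21 by oxidation and semihydrogenation. Diyne 20 comes from bis-silane 18 through lithium diynide 19. The forward alkynylation must be enantioselective and must not isomerise the Z alkene.

## Roads not taken

**Alternative 1:** The two bonds from ring A to ring B, O1–C8a and C4–C4a, are cut, so the arene arrives as an aryne and C3 is set beforehand in an acyclic malonate. Prochiral diester A1 would be desymmetrised by an esterase to half-ester A2. Its caesium carboxylate would add to the aryne released from A3 with CsF, and the resulting aryl anion would acylate itself on the remaining methyl ester and close ring B to give A4, whose acetal masks the C3'' aldehyde.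
- Merits: ring B and both arene bonds form in one operation, no phenol protecting group is needed, and enzymatic desymmetrisation of 2,2-disubstituted malonates is an established reaction class. Aldehyde 17 would be reached through A4 in about five steps, against nine in the chosen plan.
- Weak points: the enzyme must tell apart two lipophilic arms that both begin with CH2, the case in which esterases are least predictable, and a farnesyl diester is poorly soluble in buffer. The aryne can undergo ene reactions with the three trisubstituted alkenes. Protonation of the aryl anion stops the sequence at an open aryl ester. The ring closure expels an alkoxide, a nucleophile of the kind that opens 3,3-dialkylchromandiones.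
- Comparison: Alternative 1 is shorter and its stereo-defining step is known in kind, which the chosen plan cannot claim. The chosen plan sets against this a ring-enforced difference between the two arms, no free alkoxide in the presence of ring B, and release of the aldehyde in the same mild operation that closes ring B.

**Alternative 2:** The central C5''–C6'' bond of the diyne is cut. Terminal alkyne A5 (fragment 1, ring B with a C3'' propargylic carbinol) and bromoalkyne A6 (fragment 2, the silylated (S)-carbinol with the Z alkene) would be joined by a Cadiot–Chodkiewicz coupling (catalytic CuCl, NH2OH·HCl, a hindered amine). The product A7 is the same compound as 28.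
- Merits: this is the most even division of the chain. Both partners are monoalkynes, so neither a terminal silyl-diyne nor a 1-iododiyne has to be handled. The mono-alkynylation of a Z-enal that would lead to A6 is better founded than the diyne addition used here, and free hydroxyl groups are tolerated.
- Weak points: the cut does nothing for the quaternary centre, because A5 still needs an enantioselective construction of C3. The amine and hydroxylamine of the coupling medium are nucleophiles towards the aryl lactone. Homocoupling consumes a valuable partner. A5 would have to be made from 17 by a chemoselective ethynylation and desilylation, so the endgame is one to two steps longer.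
- Comparison: as an endgame this road is at least as safe in reagent stability as the chromium coupling chosen here, and it converges on the same compound. The chosen plan sets against it a shorter sequence, amine-free conditions for ring B, and an answer to C3, which this alternative leaves open.

**Alternative 3:** The C3–C1' bond is cut and farnesyl is introduced last. Hydroxycoumarin A8, carrying the three-carbon arm as a silyl ether, would attack the π-allyl complex formed from carbonate A9 with Pd2(dba)3 (zerovalent palladium) and the C2-symmetric bis(2-diphenylphosphinobenzamide) of trans-1,2-diaminocyclohexane. The product A10 would give 17 after desilylation and oxidation.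
- Merits: A8 is one reductive alkylation away from a commercial coumarin, so 17 would be reached in about four steps, fewer than half the number of the chosen plan. Asymmetric allylic alkylation of cyclic 1,3-dicarbonyl nucleophiles is a known reaction class, and the enolate is cyclic here as well.
- Weak points: the stereocentre forms on the nucleophile, outside the first coordination sphere of the metal. The ambident coumarin anion can be allylated on O4. The unsymmetrical farnesyl π-allyl can be attacked at C1' or C3' and can lose its 2E geometry by π–σ–π isomerisation. Two adjustments (deprotection, oxidation) are needed at C3''.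
- Comparison: in step count and in degree of precedent this road is superior. The chosen plan sets against it three points. Farnesyl is attached by a plain SN2 alkylation with no regiochemical or geometrical risk. C- versus O-selectivity is self-correcting, because an O-aroyl ketene acetal returns to the ion pair. C3'' emerges at the aldehyde level without redox or protecting-group steps.

Key step: step 8

Assumption 1: (S)-benzotetramisole is taken to be the antipode that leads to (R)-15; the sense cannot be derived from precedent for this substrate class, and (R)-benzotetramisole is used if the opposite holds.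
Assumption 2: (S,S)-ProPhenol is taken to deliver the diynyl group to the Re face of 23, which gives (S)-25; if the opposite sense is found, the (R,R)-ligand is used.

## Route

Step 1
Reactants: 1 methyl 5,5-dimethoxypentanoate; 2 (2E,6E)-farnesyl bromide
Product: 4 methyl rac-2-[(2E,6E)-farnesyl]-5,5-dimethoxypentanoate, via lithium ester enolate 3 (not isolated)
Conditions: LiN(iPr)2, THF, −78 °C; then 2, DMPU, −78 → −30 °C
Reagents that add atoms: none
Why: Kinetic ester enolate alkylation (SN2) with a reactive primary allylic bromide; the acetal is inert to the amide base and the farnesyl geometry is not involved. The new α-centre is racemic, which does not matter because it becomes sp2 in step 4.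

Step 2
Reactants: 4 methyl rac-2-[(2E,6E)-farnesyl]-5,5-dimethoxypentanoate
Product: 6 rac-2-[(2E,6E)-farnesyl]-5-oxopentanoic acid, via lithium carboxylate 5 (not isolated)
Conditions: LiOH, THF/MeOH/H2O, 40 °C; then 1 M HCl to pH 2, THF/H2O, rt
Reagents that add atoms: lithium hydroxide, [Li+].[OH-]; water, O
Why: Saponification followed by aqueous acid hydrolysis of the dimethyl acetal; dilute acid at room temperature should leave the trisubstituted alkenes alone. The product equilibrates with its cyclic pseudo-acid (6-hydroxy-δ-lactone) form, which is the species that dehydrates in step 3.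

Step 3
Reactants: 6 rac-2-[(2E,6E)-farnesyl]-5-oxopentanoic acid
Product: 7 rac-3-[(2E,6E)-farnesyl]-3,4-dihydro-2H-pyran-2-one
Conditions: TsOH·H2O (5 mol%), benzene, reflux, Dean–Stark trap
Reagents that add atoms: none
Why: Acid-catalysed enol lactonisation (cyclodehydration of a δ-aldehydo acid): the pseudo-acid form of 6 loses water through an acyloxycarbenium ion and a C5 proton, and azeotropic removal of water drives the reaction. Catalytic TsOH in hot benzene is the regime in which isoprenoid chains ordinarily survive, as in ketalisations of polyprenyl ketones.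

Step 4
Reactants: 7 rac-3-[(2E,6E)-farnesyl]-3,4-dihydro-2H-pyran-2-one
Product: 9 3-[(2E,6E)-farnesyl]-2-(trimethylsilyloxy)-4H-pyran, via lithium lactone enolate 8 (not isolated)
Conditions: Me3SiCl, THF, −78 °C; then LiN(iPr)2 added slowly (internal quench), −78 °C; pentane, filtration under argon, used crude
Reagents that add atoms: chlorotrimethylsilane, C[Si](C)(C)Cl
Why: Kinetic deprotonation α to the lactone carbonyl and O-silylation (silyl ketene acetal formation). The internal quench at −78 °C traps enolate 8 before it can open to a ketene by expelling its enolate leaving group, and the ring allows only one ketene acetal geometry.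

Step 5
Reactants: 10 salicylic acid
Product: 12 2-(tert-butyldimethylsilyloxy)benzoic acid, via bis-silyl salicylate 11 (not isolated)
Conditions: tBuMe2SiCl (2.3 equiv), imidazole, DMF, rt; then AcOH/THF/H2O, rt
Reagents that add atoms: tert-butyldimethylsilyl chloride, CC(C)(C)[Si](C)(C)Cl
Why: Exhaustive silylation followed by selective hydrolysis of the much more labile silyl ester; the aryl silyl ether should survive dilute aqueous acetic acid.

Step 6
Reactants: 12 2-(tert-butyldimethylsilyloxy)benzoic acid
Product: 13 2-(tert-butyldimethylsilyloxy)benzoyl chloride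
Conditions: 1-chloro-N,N,2-trimethylprop-1-en-1-amine (1.1 equiv), CH2Cl2, 0 °C → rt; concentrated, used crude
Reagents that add atoms: 1-chloro-N,N,2-trimethylprop-1-en-1-amine, CC(C)=C(Cl)N(C)C
Why: Acid chloride formation with an α-chloroenamine (Ghosez reagent) under neutral conditions; the only co-product is a tertiary amide and no HCl is set free, so the aryl silyl ether is kept.

Step 7
Reactants: 12 2-(tert-butyldimethylsilyloxy)benzoic acid; 13 2-(tert-butyldimethylsilyloxy)benzoyl chloride
Product: 14 2-(tert-butyldimethylsilyloxy)benzoic anhydride
Conditions: 12 (1.0 equiv), 13 (1.0 equiv), pyridine (1.1 equiv), CH2Cl2, 0 °C → rt; pentane, filtration, concentration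
Reagents that add atoms: none
Why: Acylation of a carboxylic acid by an acid chloride in the presence of pyridine gives the symmetrical anhydride; the conditions are anhydrous and weakly basic, so the aryl silyl ethers are kept, and the pyridinium salt is removed by filtration from pentane.

Step 8
Reactants: 9 3-[(2E,6E)-farnesyl]-2-(trimethylsilyloxy)-4H-pyran; 14 2-(tert-butyldimethylsilyloxy)benzoic anhydride
Product: 15 (R)-3-[2-(tert-butyldimethylsilyloxy)benzoyl]-3-[(2E,6E)-farnesyl]-3,4-dihydro-2H-pyran-2-one
Conditions: 14 (1.3 equiv), (S)-benzotetramisole (C15H12N2S, 10 mol%), CH2Cl2, −40 °C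
Reagents that add atoms: none
Why: Proposed new method: benzotetramisole is aroylated by 14 to an N-aroyl isothiouronium carboxylate, the carboxylate strips Me3Si from 9, and the chiral acyl cation and the cyclic lactone enolate then combine within the ion pair at C3, forming the C3–C4 bond and releasing the catalyst. The closest known reaction type is the chiral-nucleophile-catalysed C-acylation of lactone-derived silyl ketene acetals with anhydrides (Steglich-type acyl transfer); new here are the ortho-substituted aroyl donor, the α-alkyl enolate and the enol-lactone acetal. No ring is closed. The C3 stereocentre is controlled by the catalyst: the acyl group lies coplanar with the isothiouronium (carbonyl oxygen syn to sulfur), the C2 phenyl group blocks one face, and the enolate must bond from the open face. Because the ring of 9 holds C1'' inside and farnesyl outside, there is one enolate geometry, and the catalyst only has to choose between the two enantiotopic faces, which it can read through the fixed in-plane arrangement of ring oxygen, oxyanion, ring CH2 and farnesyl. The step needs C- over O-aroylation; an O-aroyl ketene acetal is itself an acyl donor to the catalyst and returns to the ion pair, whereas 15 has no α-hydrogen and cannot revert. The bulky ortho silyloxy group slows the uncatalysed reaction of 14 with 9, and −40 °C suppresses ring opening of the enolate to a ketene.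

Step 9
Reactants: 15 (R)-3-[2-(tert-butyldimethylsilyloxy)benzoyl]-3-[(2E,6E)-farnesyl]-3,4-dihydro-2H-pyran-2-one
Product: 17 3-{(S)-3-[(2E,6E)-farnesyl]-2,4-dioxochroman-3-yl}propanal, via free phenol 16 (not isolated)
Conditions: HF·pyridine, pyridine, THF, 0 °C; then Et3N, 0 °C → rt
Reagents that add atoms: none
Why: Fluoride desilylation followed by base-triggered intramolecular transacylation (translactonisation): the phenoxide of 16 attacks the enol-lactone carbonyl in a six-membered exo-trig closure that forms O1–C2, the tetrahedral intermediate expels the enolate oxygen, and protonation at C2'' gives the C3'' aldehyde. The enol-to-aldehyde tautomerisation makes the acyl transfer irreversible. No bond at C3 is broken, so its configuration is kept; the descriptor changes from R to S only because the ligand priorities change.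

Step 10
Reactants: 18 1,4-bis(trimethylsilyl)buta-1,3-diyne
Product: 20 buta-1,3-diyn-1-yl(trimethyl)silane, via lithium diynide 19 (not isolated)
Conditions: MeLi·LiBr (1.0 equiv), Et2O, 0 °C → rt; then aq NH4Cl, 0 °C; dried solution used directly
Reagents that add atoms: none
Why: Selective monodesilylation: methyllithium attacks one silicon and releases the sp carbanion, which is protonated on quenching; the second silyl group is retained because the diynide anion deactivates it.

Step 11
Reactants: 21 dec-2-yn-1-ol
Product: 22 (Z)-dec-2-en-1-ol
Conditions: H2 (1 atm), Pd/CaCO3 poisoned with Pb(OAc)2 (Lindlar catalyst), quinoline, hexane, rt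
Reagents that add atoms: none
Why: Lindlar semihydrogenation; syn delivery of hydrogen on the poisoned surface gives the Z alkene and stops before the alkane.

Step 12
Reactants: 22 (Z)-dec-2-en-1-ol
Product: 23 (Z)-dec-2-enal
Conditions: Dess–Martin periodinane, NaHCO3, CH2Cl2, 0 °C; used at once
Reagents that add atoms: none
Why: Buffered Dess–Martin oxidation of an allylic alcohol; the neutral, cold conditions and immediate use should preserve the Z geometry of the enal.

Step 13
Reactants: 23 (Z)-dec-2-enal; 20 buta-1,3-diyn-1-yl(trimethyl)silane
Product: 25 (S,Z)-1-(trimethylsilyl)tetradec-6-ene-1,3-diyn-5-ol, via methylzinc diynide 24 (not isolated)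
Conditions: 20 (3 equiv), Me2Zn (3 equiv), (S,S)-ProPhenol (10 mol%), Ph3P=O (20 mol%), toluene, 0 °C; then 23, 4 °C; aq NH4Cl
Reagents that add atoms: none
Why: Catalytic asymmetric alkynylation of an aldehyde: Me2Zn converts 20 into zinc alkynylide 24, and the dinuclear complex formed from Me2Zn and the ProPhenol ligand holds aldehyde and alkynylide on neighbouring zinc atoms so that the diynyl group is delivered to the Re face of 23, which sets C8'' as S. Enals react by 1,2-addition, and the low temperature should keep the Z alkene.

Step 14
Reactants: 25 (S,Z)-1-(trimethylsilyl)tetradec-6-ene-1,3-diyn-5-ol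
Product: 26 (S,Z)-5-(tert-butyldimethylsilyloxy)-1-(trimethylsilyl)tetradec-6-ene-1,3-diyne
Conditions: tBuMe2SiCl, imidazole, CH2Cl2, 0 °C → rt
Reagents that add atoms: tert-butyldimethylsilyl chloride, CC(C)(C)[Si](C)(C)Cl
Why: Standard silylation of a secondary alcohol; the mild base leaves the alkynylsilane and the stereocentre untouched.

Step 15
Reactants: 26 (S,Z)-5-(tert-butyldimethylsilyloxy)-1-(trimethylsilyl)tetradec-6-ene-1,3-diyne
Product: 27 (S,Z)-5-(tert-butyldimethylsilyloxy)-1-iodotetradec-6-ene-1,3-diyne
Conditions: N-iodosuccinimide, AgNO3 (10 mol%), DMF, rt, dark; used at once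
Reagents that add atoms: N-iodosuccinimide, O=C1CCC(=O)N1I
Why: Silver-catalysed iododesilylation: AgNO3 converts the alkynylsilane into a silver acetylide that is iodinated by N-iodosuccinimide, giving the 1-iododiyne in one operation. The silyl ether and the Z alkene are inert under these neutral conditions.

Step 16
Reactants: 17 3-{(S)-3-[(2E,6E)-farnesyl]-2,4-dioxochroman-3-yl}propanal; 27 (S,Z)-5-(tert-butyldimethylsilyloxy)-1-iodotetradec-6-ene-1,3-diyne
Product: 28 (S)-3-[(8S,9Z)-8-(tert-butyldimethylsilyloxy)-3-hydroxyheptadec-9-ene-4,6-diyn-1-yl]-3-[(2E,6E)-farnesyl]chroman-2,4-dione (both C3'' epimers)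
Conditions: CrCl2 (6 equiv), THF, rt, dark
Reagents that add atoms: none
Why: Nozaki–Hiyama–Kishi-type alkynylation: two equivalents of divalent chromium insert into the C–I bond of 27 to give an alkynyl species of trivalent chromium, which adds to aldehydes but not to ketones or lactones, so the C3''–C4'' bond forms without touching ring B. The C3'' carbinol forms as both epimers, which converge in step 17.

Step 17
Reactants: 28 (S)-3-[(8S,9Z)-8-(tert-butyldimethylsilyloxy)-3-hydroxyheptadec-9-ene-4,6-diyn-1-yl]-3-[(2E,6E)-farnesyl]chroman-2,4-dione (both C3'' epimers)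
Product: 29 (S)-3-[(8S,9Z)-8-(tert-butyldimethylsilyloxy)-3-oxoheptadec-9-ene-4,6-diyn-1-yl]-3-[(2E,6E)-farnesyl]chroman-2,4-dione
Conditions: Dess–Martin periodinane, NaHCO3, CH2Cl2, 0 °C → rt
Reagents that add atoms: none
Why: Dess–Martin oxidation of a propargylic alcohol to the ynone; the buffered, non-nucleophilic conditions spare the alkenes, the silyl ether and ring B, and the C8'' oxygen is protected.

Step 18
Reactants: 29 (S)-3-[(8S,9Z)-8-(tert-butyldimethylsilyloxy)-3-oxoheptadec-9-ene-4,6-diyn-1-yl]-3-[(2E,6E)-farnesyl]chroman-2,4-dione
Product: 30 (S)-3-[(8S,9Z)-8-hydroxy-3-oxoheptadec-9-ene-4,6-diyn-1-yl]-3-[(2E,6E)-farnesyl]chroman-2,4-dione (CNP0346147.1)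
Conditions: 48% aq HF, MeCN, 0 °C
Reagents that add atoms: none
Why: Acidic fluoride desilylation of a secondary silyl ether; the absence of basic fluoride and amines avoids conjugate addition to the diynone and opening of ring B, and dilute HF at 0 °C should not ionise the C8'' carbinol, so both stereocentres are kept.

## Compound list

1 | methyl 5,5-dimethoxypentanoate | COC(OC)CCCC(=O)OC | starting material
2 | (2E,6E)-farnesyl bromide | BrC/C=C(\C)CC/C=C(\C)CCC=C(C)C | starting material
3 | lithium enolate of methyl 5,5-dimethoxypentanoate | [Li+].[O-]C(OC)=CCCC(OC)OC | intermediate (not isolated)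
4 | methyl rac-2-[(2E,6E)-farnesyl]-5,5-dimethoxypentanoate | COC(=O)C(CCC(OC)OC)C/C=C(\C)CC/C=C(\C)CCC=C(C)C | intermediate
5 | lithium rac-2-[(2E,6E)-farnesyl]-5,5-dimethoxypentanoate | [Li+].[O-]C(=O)C(CCC(OC)OC)C/C=C(\C)CC/C=C(\C)CCC=C(C)C | intermediate (not isolated)
6 | rac-2-[(2E,6E)-farnesyl]-5-oxopentanoic acid | OC(=O)C(CCC=O)C/C=C(\C)CC/C=C(\C)CCC=C(C)C | intermediate
7 | rac-3-[(2E,6E)-farnesyl]-3,4-dihydro-2H-pyran-2-one | O=C1OC=CCC1C/C=C(\C)CC/C=C(\C)CCC=C(C)C | intermediate
8 | lithium 3-[(2E,6E)-farnesyl]-4H-pyran-2-olate | [Li+].[O-]C1=C(C/C=C(\C)CC/C=C(\C)CCC=C(C)C)CC=CO1 | intermediate (not isolated)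
9 | 3-[(2E,6E)-farnesyl]-2-(trimethylsilyloxy)-4H-pyran | C[Si](C)(C)OC1=C(C/C=C(\C)CC/C=C(\C)CCC=C(C)C)CC=CO1 | intermediate
10 | salicylic acid | OC(=O)c1ccccc1O | starting material
11 | tert-butyldimethylsilyl 2-(tert-butyldimethylsilyloxy)benzoate | CC(C)(C)[Si](C)(C)OC(=O)c1ccccc1O[Si](C)(C)C(C)(C)C | intermediate (not isolated)
12 | 2-(tert-butyldimethylsilyloxy)benzoic acid | CC(C)(C)[Si](C)(C)Oc1ccccc1C(=O)O | intermediate
13 | 2-(tert-butyldimethylsilyloxy)benzoyl chloride | CC(C)(C)[Si](C)(C)Oc1ccccc1C(=O)Cl | intermediate
14 | 2-(tert-butyldimethylsilyloxy)benzoic anhydride | CC(C)(C)[Si](C)(C)Oc1ccccc1C(=O)OC(=O)c1ccccc1O[Si](C)(C)C(C)(C)C | intermediate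
15 | (R)-3-[2-(tert-butyldimethylsilyloxy)benzoyl]-3-[(2E,6E)-farnesyl]-3,4-dihydro-2H-pyran-2-one | O=C1OC=CC[C@@]1(C(=O)c2ccccc2O[Si](C)(C)C(C)(C)C)C/C=C(\C)CC/C=C(\C)CCC=C(C)C | intermediate
16 | (R)-3-[(2E,6E)-farnesyl]-3-(2-hydroxybenzoyl)-3,4-dihydro-2H-pyran-2-one | O=C1OC=CC[C@@]1(C(=O)c2ccccc2O)C/C=C(\C)CC/C=C(\C)CCC=C(C)C | intermediate (not isolated)
17 | 3-{(S)-3-[(2E,6E)-farnesyl]-2,4-dioxochroman-3-yl}propanal | O=CCC[C@@]1(C/C=C(\C)CC/C=C(\C)CCC=C(C)C)C(=O)Oc2ccccc2C1=O | intermediate
18 | 1,4-bis(trimethylsilyl)buta-1,3-diyne | C[Si](C)(C)C#CC#C[Si](C)(C)C | starting material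
19 | lithium 4-(trimethylsilyl)buta-1,3-diyn-1-ide | [Li]C#CC#C[Si](C)(C)C | intermediate (not isolated)
20 | buta-1,3-diyn-1-yl(trimethyl)silane | C#CC#C[Si](C)(C)C | intermediate
21 | dec-2-yn-1-ol | CCCCCCCC#CCO | starting material
22 | (Z)-dec-2-en-1-ol | CCCCCCC/C=C\CO | intermediate
23 | (Z)-dec-2-enal | CCCCCCC/C=C\C=O | intermediate
24 | methyl[4-(trimethylsilyl)buta-1,3-diyn-1-yl]zinc | C[Zn]C#CC#C[Si](C)(C)C | intermediate (not isolated)
25 | (S,Z)-1-(trimethylsilyl)tetradec-6-ene-1,3-diyn-5-ol | CCCCCCC/C=C\[C@H](O)C#CC#C[Si](C)(C)C | intermediate
26 | (S,Z)-5-(tert-butyldimethylsilyloxy)-1-(trimethylsilyl)tetradec-6-ene-1,3-diyne | CCCCCCC/C=C\[C@H](O[Si](C)(C)C(C)(C)C)C#CC#C[Si](C)(C)C | intermediate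
27 | (S,Z)-5-(tert-butyldimethylsilyloxy)-1-iodotetradec-6-ene-1,3-diyne | CCCCCCC/C=C\[C@H](O[Si](C)(C)C(C)(C)C)C#CC#CI | intermediate
28 | (S)-3-[(8S,9Z)-8-(tert-butyldimethylsilyloxy)-3-hydroxyheptadec-9-ene-4,6-diyn-1-yl]-3-[(2E,6E)-farnesyl]chroman-2,4-dione (both C3'' epimers) | CCCCCCC/C=C\[C@H](O[Si](C)(C)C(C)(C)C)C#CC#CC(O)CC[C@@]1(C/C=C(\C)CC/C=C(\C)CCC=C(C)C)C(=O)Oc2ccccc2C1=O | intermediate
29 | (S)-3-[(8S,9Z)-8-(tert-butyldimethylsilyloxy)-3-oxoheptadec-9-ene-4,6-diyn-1-yl]-3-[(2E,6E)-farnesyl]chroman-2,4-dione | CCCCCCC/C=C\[C@H](O[Si](C)(C)C(C)(C)C)C#CC#CC(=O)CC[C@@]1(C/C=C(\C)CC/C=C(\C)CCC=C(C)C)C(=O)Oc2ccccc2C1=O | intermediate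
30 | (S)-3-[(8S,9Z)-8-hydroxy-3-oxoheptadec-9-ene-4,6-diyn-1-yl]-3-[(2E,6E)-farnesyl]chroman-2,4-dione (CNP0346147.1) | CCCCCCC/C=C\[C@H](O)C#CC#CC(=O)CC[C@@]1(C/C=C(\C)CC/C=C(\C)CCC=C(C)C)C(=O)Oc2ccccc2C1=O | target

## Step count and least certain steps

Total step count: 18. Longest linear sequence: 9 steps (steps 1, 2, 3, 4, 8, 9, 16, 17, 18).

**Step 8 (key step, proposed new method).** The most likely failure is poor facial discrimination for an α-alkyl enolate, a class on which this type of acyl transfer is not established. The second is slow C–C bond formation between a fully substituted enolate carbon and an ortho-hindered acyl isothiouronium. That would let O-aroylation, hydrolysis of the moisture-sensitive ketene acetal, or ring opening of the enolate to a ketene take over.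
Fallback (sets out from 7 and 14, returns at 15): the lithium enolate 8, generated from 7 with LiN(iPr)2 at −78 °C, is C-aroylated directly with 14 in a Claisen-type acylation. This gives racemic 3-[2-(tert-butyldimethylsilyloxy)benzoyl]-3-farnesyl-3,4-dihydro-2H-pyran-2-one F1. Preparative chromatography on a chiral stationary phase then delivers 15 and sets aside the (S)-antipode F2.

**Step 3.** Acid-induced cyclisation or double-bond migration in the farnesyl chain may compete with cyclodehydration, and intermolecular pseudo-anhydride formation may take the place of ring dehydration.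
Fallback (sets out from 1 and 2, returns at 7): the order is reversed so that no polyene meets acid. Ester 1 is saponified and its acetal hydrolysed to 5-oxopentanoic acid F3. F3 is cyclodehydrated (TsOH, toluene, Dean–Stark) to 3,4-dihydro-2H-pyran-2-one F4. Its lithium enolate, lithium 4H-pyran-2-olate F5 (LiN(iPr)2, THF, −78 °C), is alkylated with 2 in the presence of DMPU to give 7.

**Step 13.** Z to E isomerisation of the enal may occur before or during the addition, through reversible conjugate addition of Lewis bases. Enantioselectivity may also be lower than for the E-enals on which this alkynylation is best established, and volatile 20 may be lost.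
Fallback (sets out from 18 and 23, returns at 25): lithium diynide 19, made from 18 as in step 10, is added to 23 at −78 °C without Lewis acid or amine. This gives racemic (Z)-1-(trimethylsilyl)tetradec-6-ene-1,3-diyn-5-ol F6. Kinetic resolution by lipase-catalysed acetylation (Burkholderia cepacia lipase, vinyl acetate, hexane) follows. By the empirical rule for secondary alcohols, with the alkenyl arm as the large group, this is expected to convert the (S)-enantiomer into (S,Z)-1-(trimethylsilyl)tetradec-6-ene-1,3-diyn-5-yl acetate F7. The (R)-alcohol, (R,Z)-1-(trimethylsilyl)tetradec-6-ene-1,3-diyn-5-ol F8, is left behind. F7 is cleaved with iBu2AlH at −78 °C, which spares the alkynylsilane, to give 25.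

**Step 16.** Reductive homocoupling or decomposition of the light- and heat-sensitive 1-iododiyne at chromium may outrun addition to the aldehyde, and a sluggish addition would leave 17 open to aldol self-condensation.
Fallback (sets out from 17 and 26, returns at 29): the ynone is made by acylation in place of addition and oxidation. Aldehyde 17 is oxidised (NaClO2, NaH2PO4, 2-methyl-2-butene) to 3-{(S)-3-farnesyl-2,4-dioxochroman-3-yl}propanoic acid F9. F9 is converted under neutral conditions with 1-chloro-N,N,2-trimethylprop-1-en-1-amine into the acid chloride 3-{(S)-3-farnesyl-2,4-dioxochroman-3-yl}propanoyl chloride F10. Silyl ether 26 is C-desilylated (K2CO3, MeOH, 0 °C) to (S,Z)-5-(tert-butyldimethylsilyloxy)tetradec-6-ene-1,3-diyne F11. Acyl Sonogashira coupling of F10 with F11 (PdCl2(PPh3)2, CuI, Et3N, THF) gives 29 directly, so step 17 is not needed.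

## Further compounds

F1 | step 8 | rac-3-[2-(tert-butyldimethylsilyloxy)benzoyl]-3-[(2E,6E)-farnesyl]-3,4-dihydro-2H-pyran-2-one | O=C1OC=CCC1(C(=O)c2ccccc2O[Si](C)(C)C(C)(C)C)C/C=C(\C)CC/C=C(\C)CCC=C(C)C
F2 | step 8 | (S)-3-[2-(tert-butyldimethylsilyloxy)benzoyl]-3-[(2E,6E)-farnesyl]-3,4-dihydro-2H-pyran-2-one | O=C1OC=CC[C@]1(C(=O)c2ccccc2O[Si](C)(C)C(C)(C)C)C/C=C(\C)CC/C=C(\C)CCC=C(C)C
F3 | step 3 | 5-oxopentanoic acid | O=CCCCC(=O)O
F4 | step 3 | 3,4-dihydro-2H-pyran-2-one | O=C1CCC=CO1
F5 | step 3 | lithium 4H-pyran-2-olate | [Li+].[O-]C1=CCC=CO1
F6 | step 13 | rac-(Z)-1-(trimethylsilyl)tetradec-6-ene-1,3-diyn-5-ol | CCCCCCC/C=C\C(O)C#CC#C[Si](C)(C)C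
F7 | step 13 | (S,Z)-1-(trimethylsilyl)tetradec-6-ene-1,3-diyn-5-yl acetate | CCCCCCC/C=C\[C@H](OC(C)=O)C#CC#C[Si](C)(C)C
F8 | step 13 | (R,Z)-1-(trimethylsilyl)tetradec-6-ene-1,3-diyn-5-ol | CCCCCCC/C=C\[C@@H](O)C#CC#C[Si](C)(C)C
F9 | step 16 | 3-{(S)-3-[(2E,6E)-farnesyl]-2,4-dioxochroman-3-yl}propanoic acid | OC(=O)CC[C@@]1(C/C=C(\C)CC/C=C(\C)CCC=C(C)C)C(=O)Oc2ccccc2C1=O
F10 | step 16 | 3-{(S)-3-[(2E,6E)-farnesyl]-2,4-dioxochroman-3-yl}propanoyl chloride | ClC(=O)CC[C@@]1(C/C=C(\C)CC/C=C(\C)CCC=C(C)C)C(=O)Oc2ccccc2C1=O
F11 | step 16 | (S,Z)-5-(tert-butyldimethylsilyloxy)tetradec-6-ene-1,3-diyne | CCCCCCC/C=C\[C@H](O[Si](C)(C)C(C)(C)C)C#CC#C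
A1 | alternative 1 | dimethyl 2-(3,3-dimethoxypropyl)-2-[(2E,6E)-farnesyl]malonate | COC(OC)CCC(C/C=C(\C)CC/C=C(\C)CCC=C(C)C)(C(=O)OC)C(=O)OC
A2 | alternative 1 | (R)-2-(3,3-dimethoxypropyl)-2-[(2E,6E)-farnesyl]malonic acid monomethyl ester | COC(OC)CC[C@@](C/C=C(\C)CC/C=C(\C)CCC=C(C)C)(C(=O)O)C(=O)OC
A3 | alternative 1 | 2-(trimethylsilyl)phenyl trifluoromethanesulfonate | C[Si](C)(C)c1ccccc1OS(=O)(=O)C(F)(F)F
A4 | alternative 1 | (S)-3-(3,3-dimethoxypropyl)-3-[(2E,6E)-farnesyl]chroman-2,4-dione | COC(OC)CC[C@@]1(C/C=C(\C)CC/C=C(\C)CCC=C(C)C)C(=O)Oc2ccccc2C1=O
A5 | alternative 2 | (S)-3-[(2E,6E)-farnesyl]-3-(3-hydroxypent-4-yn-1-yl)chroman-2,4-dione | C#CC(O)CC[C@@]1(C/C=C(\C)CC/C=C(\C)CCC=C(C)C)C(=O)Oc2ccccc2C1=O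
A6 | alternative 2 | (S,Z)-1-bromo-3-(tert-butyldimethylsilyloxy)dodec-4-en-1-yne | CCCCCCC/C=C\[C@H](O[Si](C)(C)C(C)(C)C)C#CBr
A7 | alternative 2 | (S)-3-[(8S,9Z)-8-(tert-butyldimethylsilyloxy)-3-hydroxyheptadec-9-ene-4,6-diyn-1-yl]-3-[(2E,6E)-farnesyl]chroman-2,4-dione | CCCCCCC/C=C\[C@H](O[Si](C)(C)C(C)(C)C)C#CC#CC(O)CC[C@@]1(C/C=C(\C)CC/C=C(\C)CCC=C(C)C)C(=O)Oc2ccccc2C1=O
A8 | alternative 3 | 3-[3-(tert-butyldimethylsilyloxy)propyl]-4-hydroxycoumarin | CC(C)(C)[Si](C)(C)OCCCc1c(O)c2ccccc2oc1=O
A9 | alternative 3 | (2E,6E)-farnesyl methyl carbonate | COC(=O)OC/C=C(\C)CC/C=C(\C)CCC=C(C)C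
A10 | alternative 3 | (S)-3-[3-(tert-butyldimethylsilyloxy)propyl]-3-[(2E,6E)-farnesyl]chroman-2,4-dione | CC(C)(C)[Si](C)(C)OCCC[C@@]1(C/C=C(\C)CC/C=C(\C)CCC=C(C)C)C(=O)Oc2ccccc2C1=O
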